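**Plan**
- Locants follow isoflavone numbering: ring B is C1'–C6', ring D is O–C2''–C3'' fused at C4'/C3', rings A and C are the chromone. The retrosynthesis cuts the C3–C1' biaryl bond, the two C–CH3 bonds of the carbinol, both ring D bonds to C2'' (C3''–C2'' and O–C2'') and finally C3'–C3''.
- Enabling feature: the C3'' methylene and the ring D oxygen sit on the adjacent ring B carbons C3' and C4', so ring B with these two atoms is an ortho-quinone methide, and C2'' can come from a one-carbon, ester-bearing ylide.
- Forward order: a ring B phenol from 6-bromoisovanillin is hydroxymethylated at C3' and converted into a sulfone; ring D is closed by the (4+1) annulation; the ester becomes CMe2OH; C1' is borylated and joined to a preformed 3-iodochromone (rings A and C); hydrogenolysis frees the three phenols.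
- Stereochemistry: C2'' (S) is the only stereocentre. It is set in the annulation by a cinchona-derived ammonium group bonded to the ylide carbon and is not a reacting atom afterwards.

Key step: step 9

Assumption: the sense of induction of a cinchona ammonium ylide on an unsubstituted methide is not established, so the pseudoenantiomer that gives the (S) ester is chosen by trial.

**Step 1**
Reactants: 1 2-bromo-5-hydroxy-4-methoxybenzaldehyde (6-bromoisovanillin)
Product: 2 2-bromo-4-methoxy-5-(methoxymethoxy)benzaldehyde
Conditions: MOMCl, iPr2NEt, CH2Cl2, 0 °C to rt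
Reagents that add atoms: chloromethyl methyl ether, COCCl
Why: Williamson-type O-alkylation of the single phenol gives the MOM acetal, which masks the future ring D oxygen (on C4') through the oxidation and benzylation that follow and leaves aldehyde and aryl bromide untouched.

**Step 2**
Reactants: 2 2-bromo-4-methoxy-5-(methoxymethoxy)benzaldehyde
Product: 4 2-bromo-4-methoxy-5-(methoxymethoxy)phenol, via aryl formate 3 (not isolated)
Conditions: mCPBA, CH2Cl2, 0 °C to rt; then K2CO3 (cat.), MeOH, rt
Reagents that add atoms: meta-chloroperoxybenzoic acid, OOC(=O)c1cccc(Cl)c1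
Why: In this Baeyer–Villiger oxidation the aryl group, activated by its para methoxyl, should migrate in preference to hydride, and base-catalysed methanolysis of the formate then frees the C2' oxygen as a phenol without disturbing the MOM acetal.

**Step 3**
Reactants: 4 2-bromo-4-methoxy-5-(methoxymethoxy)phenol
Product: 5 1-(benzyloxy)-2-bromo-4-methoxy-5-(methoxymethoxy)benzene
Conditions: BnBr, K2CO3, DMF, rt
Reagents that add atoms: benzyl bromide, BrCc1ccccc1
Why: Williamson ether synthesis places a benzyl group on the C2' oxygen, a group that should survive acid, carbonate base, organometallic reagents and palladium coupling and leaves together with the other benzyl ethers at the end.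

**Step 4**
Reactants: 5 1-(benzyloxy)-2-bromo-4-methoxy-5-(methoxymethoxy)benzene
Product: 6 5-(benzyloxy)-4-bromo-2-methoxyphenol
Conditions: HCl (cat.), MeOH, 40 °C
Reagents that add atoms: none
Why: Acid-catalysed acetal exchange with methanol removes the MOM group selectively, since benzyl aryl ether, methyl ether and aryl bromide are stable to dilute methanolic acid.

**Step 5**
Reactants: 6 5-(benzyloxy)-4-bromo-2-methoxyphenol
Product: 8 3-(benzyloxy)-4-bromo-2-(hydroxymethyl)-6-methoxyphenol, via benzodioxaborinine 7 (not isolated)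
Conditions: PhB(OH)2, (CH2O)n, EtCO2H (cat.), toluene, reflux with water removal; then 30% H2O2, THF, 0 °C to rt
Reagents that add atoms: paraformaldehyde (as formaldehyde), C=O
Why: In this boronate-templated ortho-hydroxymethylation the aryl phenylboronate delivers formaldehyde intramolecularly to C3', the only free carbon ortho to the phenol, the six-membered dioxaborinine prevents a second condensation, and oxidative cleavage of the phenyl–boron unit releases the salicyl alcohol.

**Step 6**
Reactants: 8 3-(benzyloxy)-4-bromo-2-(hydroxymethyl)-6-methoxyphenol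
Product: 9 3-(benzyloxy)-4-bromo-6-methoxy-2-(tosylmethyl)phenol
Conditions: p-TolSO2Na, HCO2H/H2O, rt
Reagents that add atoms: sodium p-toluenesulfinate, Cc1ccc(S(=O)[O-])cc1.[Na+]
Why: Acid-promoted benzylic substitution (SN1 through the ortho-hydroxybenzyl cation) by the sulfur atom of the sulfinate is the usual way to 2-(sulfonylmethyl)phenols, and an excess of sulfinate should outcompete the arene as nucleophile.

**Step 7**
Reactants: 10 quinine or quinidine
Product: 11 9-O-methylquinine or -quinidine (alkaloid methyl ether, configuration unchanged)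
Conditions: NaH, DMF, 0 °C; then MeI, 0 °C to rt
Reagents that add atoms: iodomethane, CI
Why: Williamson O-methylation of the preformed C9 alkoxide, which is far more nucleophilic than the quinuclidine nitrogen, caps the hydroxyl so that it can later neither lactonise onto the ester nor trap the methide.

**Step 8**
Reactants: 11 9-O-methylquinine or -quinidine; 12 methyl bromoacetate
Product: 13 N-(2-methoxy-2-oxoethyl)-9-O-methylquininium or -quinidinium bromide (alkylated at the quinuclidine nitrogen)
Conditions: THF, rt
Reagents that add atoms: none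
Why: Menshutkin quaternisation takes place at the quinuclidine nitrogen, the most nucleophilic site, with the reactive α-bromo ester, and the ammonium bromide should precipitate from THF.

**Step 9**
Reactants: 9 3-(benzyloxy)-4-bromo-6-methoxy-2-(tosylmethyl)phenol; 13 N-(2-methoxy-2-oxoethyl)-9-O-methylquininium or -quinidinium bromide (the one that delivers the (S) ester)
Product: 17 methyl (S)-4-(benzyloxy)-5-bromo-7-methoxy-2,3-dihydrobenzofuran-2-carboxylate, via ammonium ylide 14 (not isolated), via ortho-quinone methide 15 (not isolated), via phenoxide ammonium betaine 16 (not isolated)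
Conditions: Cs2CO3, CH2Cl2, 0 °C to rt
Reagents that add atoms: none
Why: Proposed new method: Cs2CO3 turns phenol 9 into a phenoxide that expels p-toluenesulfinate to give methide 15 and deprotonates salt 13 to ylide 14, whose carbon adds to the exocyclic CH2 (forming C3''–C2'' and rearomatising ring B) to give betaine 16; the phenoxide then displaces amine 11 at the ester-bearing carbon with inversion (forming O–C2''), which closes ring D in a 5-exo-tet mode. The closest known reactions are the base-mediated (4+1) annulation of in situ ortho-quinone methides with cinchona ammonium ylides, shown for methides substituted at the exocyclic carbon, and the alkaloid-ylide cyclopropanation of acrylates, where a CH2 acceptor terminus likewise leaves the onium-bearing carbon as a controlled centre; a CH2 methide with C2'' as the sole new stereocentre is the untested element. C2'' is controlled by the quinuclidinium cage bonded to it: the ammonium-bearing carbon of 16 is acidic and can epimerise through ylide 14, so both diastereomeric betaines should drain through the faster ring closure, which with the appropriate alkaloid is expected to lead to the (S) ester. Site selectivity is fixed by the substrate, because the methoxyl at C5' and the benzyl ether at C2' leave C3'/C4' as the only place where a methide can form. Chemoselectivity against methide dimerisation should be secured by slow release of 15 from the sulfone under heterogeneous carbonate, with reversible re-addition of sulfinate as a reservoir and the ylide kept in excess; the mild base should not epimerise the product ester.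

**Step 10**
Reactants: 17 methyl (S)-4-(benzyloxy)-5-bromo-7-methoxy-2,3-dihydrobenzofuran-2-carboxylate
Product: 18 (S)-2-[4-(benzyloxy)-5-bromo-7-methoxy-2,3-dihydrobenzofuran-2-yl]propan-2-ol
Conditions: MeMgBr, CeCl3 (anhydrous), THF, −78 to 0 °C
Reagents that add atoms: methylmagnesium bromide, C[Mg]Br
Why: Double Grignard addition to the ester gives the tertiary alcohol, the cerium-modified methyl nucleophile being too weakly basic to enolise the ester or the transient methyl ketone at C2'', so the stereocentre (not a reacting atom) should be kept and the aryl bromide left untouched.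

**Step 11**
Reactants: 18 (S)-2-[4-(benzyloxy)-5-bromo-7-methoxy-2,3-dihydrobenzofuran-2-yl]propan-2-ol
Product: 19 (S)-2-[4-(benzyloxy)-7-methoxy-5-(4,4,5,5-tetramethyl-1,3,2-dioxaborolan-2-yl)-2,3-dihydrobenzofuran-2-yl]propan-2-ol
Conditions: B2pin2, Pd(dppf)Cl2, KOAc, 1,4-dioxane, 90 °C
Reagents that add atoms: bis(pinacolato)diboron, CC1(C)OB(OC1(C)C)B1OC(C)(C)C(C)(C)O1
Why: Miyaura borylation of the aryl bromide runs under weakly basic acetate conditions that tolerate the free tertiary alcohol and the benzyl ether and turns C1' into the nucleophilic partner for the biaryl coupling.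

**Step 12**
Reactants: 20 2,4,6-trihydroxyacetophenone
Product: 21 1-[2,4-bis(benzyloxy)-6-hydroxyphenyl]ethan-1-one
Conditions: BnBr (2 equiv), K2CO3, DMF, rt
Reagents that add atoms: benzyl bromide, BrCc1ccccc1
Why: Williamson benzylation should stop at two of the three phenols because the hydroxyl hydrogen-bonded to the ketone carbonyl is the least nucleophilic and stays free for the later pyranone closure.

**Step 13**
Reactants: 21 1-[2,4-bis(benzyloxy)-6-hydroxyphenyl]ethan-1-one
Product: 23 5,7-bis(benzyloxy)-3-iodo-4H-chromen-4-one, via enaminone 22 (not isolated)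
Conditions: Me2NCH(OMe)2, toluene, 95 °C; then I2, CHCl3, rt
Reagents that add atoms: N,N-dimethylformamide dimethyl acetal, COC(OC)N(C)C; iodine, II
Why: Condensation of the methyl ketone with the formamide acetal gives the enaminone, and iodine then triggers iodocyclisation with loss of dimethylamine, the standard enaminone route to 3-iodochromones, which supplies C2 and the C3 handle in one operation.

**Step 14**
Reactants: 19 (S)-2-[4-(benzyloxy)-7-methoxy-5-(4,4,5,5-tetramethyl-1,3,2-dioxaborolan-2-yl)-2,3-dihydrobenzofuran-2-yl]propan-2-ol; 23 5,7-bis(benzyloxy)-3-iodo-4H-chromen-4-one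
Product: 24 5,7-bis(benzyloxy)-3-[(S)-4-(benzyloxy)-2-(2-hydroxypropan-2-yl)-7-methoxy-2,3-dihydrobenzofuran-5-yl]-4H-chromen-4-one
Conditions: Pd(OAc)2, SPhos, K3PO4, THF/H2O, 60 °C
Reagents that add atoms: none
Why: Suzuki–Miyaura coupling of a 3-iodochromone with an arylboronate is the established way to the isoflavone C3–C1' bond, and the electron-rich biarylphosphine allows a moderate temperature and a mild phosphate base that should spare the pyranone ring while the ortho-benzyloxy boronate transmetalates.

**Step 15**
Reactants: 24 5,7-bis(benzyloxy)-3-[(S)-4-(benzyloxy)-2-(2-hydroxypropan-2-yl)-7-methoxy-2,3-dihydrobenzofuran-5-yl]-4H-chromen-4-one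
Product: 25 5,7-dihydroxy-3-[(2S)-4-hydroxy-2-(2-hydroxypropan-2-yl)-7-methoxy-2,3-dihydrobenzofuran-5-yl]-4H-chromen-4-one (CNP0342911.1)
Conditions: H2 (1 atm), Pd/C (10% palladium on carbon), EtOAc/MeOH, rt
Reagents that add atoms: none
Why: Catalytic hydrogenolysis cleaves the three benzyl aryl ethers in one operation, and at atmospheric pressure with monitored hydrogen uptake the chromone C2=C3 bond, the tertiary alcohol and the non-benzylic O–C2'' bond are expected to stay intact, so the (S) centre is carried unchanged into the target.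

**Compound list**
1 | 2-bromo-5-hydroxy-4-methoxybenzaldehyde | COc1cc(Br)c(C=O)cc1O | starting material
2 | 2-bromo-4-methoxy-5-(methoxymethoxy)benzaldehyde | COCOc1cc(C=O)c(Br)cc1OC | intermediate
3 | 2-bromo-4-methoxy-5-(methoxymethoxy)phenyl formate | COCOc1cc(OC=O)c(Br)cc1OC | intermediate
4 | 2-bromo-4-methoxy-5-(methoxymethoxy)phenol | COCOc1cc(O)c(Br)cc1OC | intermediate
5 | 1-(benzyloxy)-2-bromo-4-methoxy-5-(methoxymethoxy)benzene | COCOc1cc(OCc2ccccc2)c(Br)cc1OC | intermediate
6 | 5-(benzyloxy)-4-bromo-2-methoxyphenol | COc1cc(Br)c(OCc2ccccc2)cc1O | intermediate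
7 | 5-(benzyloxy)-6-bromo-8-methoxy-2-phenyl-4H-1,3,2-benzodioxaborinine | COc1cc(Br)c(OCc2ccccc2)c2c1OB(c1ccccc1)OC2 | intermediate
8 | 3-(benzyloxy)-4-bromo-2-(hydroxymethyl)-6-methoxyphenol | COc1cc(Br)c(OCc2ccccc2)c(CO)c1O | intermediate
9 | 3-(benzyloxy)-4-bromo-6-methoxy-2-(tosylmethyl)phenol | COc1cc(Br)c(OCc2ccccc2)c(CS(=O)(=O)c2ccc(C)cc2)c1O | intermediate
10 | quinine or quinidine (hand not drawn here or in its derivatives) | COc1ccc2nccc(C(C3CC4CCN3CC4C=C)O)c2c1 | starting material
11 | 9-O-methylquinine or -quinidine | COc1ccc2nccc(C(C3CC4CCN3CC4C=C)OC)c2c1 | intermediate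
12 | methyl bromoacetate | COC(=O)CBr | starting material
13 | N-(2-methoxy-2-oxoethyl)-9-O-methylquininium or -quinidinium bromide | COc1ccc2nccc(C(C3CC4CC[N+]3(CC(=O)OC)CC4C=C)OC)c2c1.[Br-] | intermediate
14 | 9-O-methylquininium or -quinidinium (methoxycarbonyl)methylide (ammonium ylide) | COc1ccc2nccc(C(C3CC4CC[N+]3([CH-]C(=O)OC)CC4C=C)OC)c2c1 | intermediate
15 | 3-(benzyloxy)-4-bromo-6-methoxy-2-methylidenecyclohexa-3,5-dien-1-one (ortho-quinone methide) | C=C1C(=O)C(OC)=CC(Br)=C1OCc1ccccc1 | intermediate
16 | methyl (2R)-3-[2-(benzyloxy)-3-bromo-5-methoxy-6-oxidophenyl]-2-(9-O-methylquininium-1-yl or -quinidinium-1-yl)propanoate (betaine, reacting epimer) | COc1ccc2nccc(C(C3CC4CC[N+]3([C@@H](C(=O)OC)Cc5c([O-])c(OC)cc(Br)c5OCc5ccccc5)CC4C=C)OC)c2c1 | intermediate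
17 | methyl (S)-4-(benzyloxy)-5-bromo-7-methoxy-2,3-dihydrobenzofuran-2-carboxylate | COc1cc(Br)c(OCc2ccccc2)c2c1O[C@H](C(=O)OC)C2 | intermediate
18 | (S)-2-[4-(benzyloxy)-5-bromo-7-methoxy-2,3-dihydrobenzofuran-2-yl]propan-2-ol | COc1cc(Br)c(OCc2ccccc2)c2c1O[C@H](C(C)(C)O)C2 | intermediate
19 | (S)-2-[4-(benzyloxy)-7-methoxy-5-(4,4,5,5-tetramethyl-1,3,2-dioxaborolan-2-yl)-2,3-dihydrobenzofuran-2-yl]propan-2-ol | COc1cc(B2OC(C)(C)C(C)(C)O2)c(OCc2ccccc2)c2c1O[C@H](C(C)(C)O)C2 | intermediate
20 | 2,4,6-trihydroxyacetophenone | CC(=O)c1c(O)cc(O)cc1O | starting material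
21 | 1-[2,4-bis(benzyloxy)-6-hydroxyphenyl]ethan-1-one | CC(=O)c1c(O)cc(OCc2ccccc2)cc1OCc1ccccc1 | intermediate
22 | (E)-1-[2,4-bis(benzyloxy)-6-hydroxyphenyl]-3-(dimethylamino)prop-2-en-1-one | CN(C)/C=C/C(=O)c1c(O)cc(OCc2ccccc2)cc1OCc1ccccc1 | intermediate
23 | 5,7-bis(benzyloxy)-3-iodo-4H-chromen-4-one | O=c1c(I)coc2cc(OCc3ccccc3)cc(OCc3ccccc3)c12 | intermediate
24 | 5,7-bis(benzyloxy)-3-[(S)-4-(benzyloxy)-2-(2-hydroxypropan-2-yl)-7-methoxy-2,3-dihydrobenzofuran-5-yl]-4H-chromen-4-one | COc1cc(-c2coc3cc(OCc4ccccc4)cc(OCc4ccccc4)c3c2=O)c(OCc2ccccc2)c2c1O[C@H](C(C)(C)O)C2 | intermediate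
25 | 5,7-dihydroxy-3-[(2S)-4-hydroxy-2-(2-hydroxypropan-2-yl)-7-methoxy-2,3-dihydrobenzofuran-5-yl]-4H-chromen-4-one | COc1cc(-c2coc3cc(O)cc(O)c3c2=O)c(O)c2c1O[C@H](C(C)(C)O)C2 | target

**Totals**
Total step count: 15.
Longest linear sequence: 11 steps (steps 1–6, 9, 10, 11, 14, 15).

**Steps most likely to fail**

1. Step 9 (the step carrying the label).
- What may go wrong: the ring closure may discriminate poorly between the two faces at C2'', giving low enantiomeric excess, or the unsubstituted methide may dimerise faster than the ylide intercepts it. Enantiomeric purity should be checked at 17 or 18 and raised by recrystallisation where possible.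
- Fallback: the C2'' centre is set by reagent-controlled epoxidation of a prenyl group instead, setting out from phenol 6. Palladium-catalysed O-allylation with tert-butyl 2-methylbut-3-en-2-yl carbonate (Pd(PPh3)4, THF, 0 °C) should give the aryl 1,1-dimethylallyl ether F1. Aromatic Claisen rearrangement in hot N,N-diethylaniline moves the allyl unit to the only free ortho carbon and gives the ortho-prenylphenol F2. Silylation (TBSCl, imidazole, DMF) gives the silyl ether F3. Shi epoxidation with the D-fructose-derived ketone and KHSO5 at buffered pH should give the (R)-epoxide F4. Bu4NF in THF then frees the phenoxide, which opens the epoxide at its secondary carbon (5-exo-tet, inversion) to give the (S) alcohol 18, where the route resumes at step 11.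

2. Step 14.
- What may go wrong: protodeboronation of the electron-rich ortho-alkoxy boronate and base-induced opening of the pyranone ring may outrun transmetalation.
- Fallback: ring C is built after the carbon–carbon bond, setting out from bromide 18 and ketone 21. Bromine–lithium exchange (n-BuLi, 2.2 equiv, THF, −78 °C) and quenching with DMF should give the aldehyde F6. Claisen–Schmidt condensation with 21 (KOH, EtOH, rt) gives the 2'-hydroxychalcone F7. Oxidative 1,2-aryl migration with Tl(NO3)3·3H2O in MeOH/HC(OMe)3 gives the keto acetal F8 as a mixture of epimers at the new, later destroyed centre. Warming with HCl in MeOH cyclises it with loss of methanol to isoflavone 24, where the route resumes at step 15.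

3. Step 5.
- What may go wrong: condensation at the crowded C3' carbon, flanked by the hydroxyl and the benzyloxy group, may stall or go on to diarylmethane formation.
- Fallback: the carbon is introduced at the aldehyde oxidation level, setting out from phenol 6. Magnesium-mediated ortho-formylation (MgCl2, Et3N, paraformaldehyde, MeCN, reflux) should give the salicylaldehyde F5, and NaBH4 in MeOH at 0 °C reduces it to salicyl alcohol 8, where the route resumes at step 6.

**Further compounds**
F1 | step 9 | 1-(benzyloxy)-2-bromo-4-methoxy-5-[(2-methylbut-3-en-2-yl)oxy]benzene | COc1cc(Br)c(OCc2ccccc2)cc1OC(C)(C)C=C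
F2 | step 9 | 3-(benzyloxy)-4-bromo-6-methoxy-2-(3-methylbut-2-en-1-yl)phenol | COc1cc(Br)c(OCc2ccccc2)c(CC=C(C)C)c1O
F3 | step 9 | [3-(benzyloxy)-4-bromo-6-methoxy-2-(3-methylbut-2-en-1-yl)phenoxy](tert-butyl)dimethylsilane | COc1cc(Br)c(OCc2ccccc2)c(CC=C(C)C)c1O[Si](C)(C)C(C)(C)C
F4 | step 9 | [3-(benzyloxy)-4-bromo-2-{[(2R)-3,3-dimethyloxiran-2-yl]methyl}-6-methoxyphenoxy](tert-butyl)dimethylsilane | COc1cc(Br)c(OCc2ccccc2)c(C[C@H]2OC2(C)C)c1O[Si](C)(C)C(C)(C)C
F5 | step 5 | 2-(benzyloxy)-3-bromo-6-hydroxy-5-methoxybenzaldehyde | COc1cc(Br)c(OCc2ccccc2)c(C=O)c1O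
F6 | step 14 | (S)-4-(benzyloxy)-2-(2-hydroxypropan-2-yl)-7-methoxy-2,3-dihydrobenzofuran-5-carbaldehyde | COc1cc(C=O)c(OCc2ccccc2)c2c1O[C@H](C(C)(C)O)C2
F7 | step 14 | (E)-1-[2,4-bis(benzyloxy)-6-hydroxyphenyl]-3-[(S)-4-(benzyloxy)-2-(2-hydroxypropan-2-yl)-7-methoxy-2,3-dihydrobenzofuran-5-yl]prop-2-en-1-one | COc1cc(/C=C/C(=O)c2c(O)cc(OCc3ccccc3)cc2OCc2ccccc2)c(OCc2ccccc2)c2c1O[C@H](C(C)(C)O)C2
F8 | step 14 | 1-[2,4-bis(benzyloxy)-6-hydroxyphenyl]-2-[(S)-4-(benzyloxy)-2-(2-hydroxypropan-2-yl)-7-methoxy-2,3-dihydrobenzofuran-5-yl]-3,3-dimethoxypropan-1-one | COc1cc(C(C(OC)OC)C(=O)c2c(O)cc(OCc3ccccc3)cc2OCc2ccccc2)c(OCc2ccccc2)c2c1O[C@H](C(C)(C)O)C2
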